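**Retrosynthetic overview**
- The target is disconnected at C7 to an aryl triflate and (E)-prop-1-enylboronic acid (Suzuki–Miyaura coupling), with the syringyl phenol carried as a pivalate; the C7 oxygen is a traceless handle.
- Feature used: on ring A, C4a is para to C7 and ortho to C8a, the carbon that bears O1. A C7 phenol can therefore be oxidised with trivalent iodine and trapped at C4a by the C3 hydroxyl, forming C4a–O4 and closing the dioxane ring (O1, C2, C3, O4, C4a, C8a) last.
- The cyclisation precursor is a threo (1R,2R) 1-aryloxy-1-arylpropan-2-ol, made by anti opening of a (2S,3R) cis-epoxide at its benzylic carbon with symmetric 5-methoxyresorcinol; this fixes the trans 2,3-relationship.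
- The epoxide comes from syringaldehyde by pivaloylation, Z-selective Wittig ethylidenation and Jacobsen–Katsuki epoxidation.
- Ring order: both benzene rings are bought; the only ring formed is the 1,4-dioxane ring, in step 5.

Key step: step 5

Assumption: the (S,S)-salen manganese chloride catalyst is taken to epoxidise the Z-alkene of step 2 with the facial sense known for cis-β-methylstyrene, giving the (2S,3R)-oxirane; if the sense proves opposite, the (R,R) catalyst is used.

**Step 1**
Reactants: 1 syringaldehyde (4-hydroxy-3,5-dimethoxybenzaldehyde)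
Product: 2 4-formyl-2,6-dimethoxyphenyl pivalate
Conditions: t-BuCOCl, Et3N, DMAP (cat.), CH2Cl2, 0 °C → rt
Reagents that add atoms: pivaloyl chloride, CC(C)(C)C(=O)Cl
Why: DMAP-catalysed O-acylation (esterification) masks the only phenol of this ring as a hindered ester and makes the ring a poorer donor for steps 3 to 5.

**Step 2**
Reactants: 2 4-formyl-2,6-dimethoxyphenyl pivalate
Product: 3 2,6-dimethoxy-4-[(Z)-prop-1-enyl]phenyl pivalate
Conditions: EtPPh3Br, KN(SiMe3)2 (slightly less than the salt), THF, −78 °C → rt; minor E isomer removed on AgNO3-impregnated silica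
Reagents that add atoms: ethyltriphenylphosphonium bromide, CC[P+](c1ccccc1)(c1ccccc1)c1ccccc1.[Br-]
Why: Wittig olefination with a non-stabilised, lithium-free ylide under kinetic control passes through the cis-oxaphosphetane and should favour the Z-alkene, while the aldehyde reacts far faster than the hindered pivalate.

**Step 3**
Reactants: 3 2,6-dimethoxy-4-[(Z)-prop-1-enyl]phenyl pivalate
Product: 4 2,6-dimethoxy-4-[(2S,3R)-3-methyloxiran-2-yl]phenyl pivalate (cis-epoxide)
Conditions: (S,S)-[N,N'-bis(3,5-di-tert-butylsalicylidene)-1,2-cyclohexanediaminato]MnCl (5 mol %), 4-phenylpyridine N-oxide, aq. NaOCl (pH 11.3, Na2HPO4 buffer), CH2Cl2, 0 °C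
Reagents that add atoms: sodium hypochlorite, [Na+].[O-]Cl
Why: Jacobsen–Katsuki epoxidation, in which the oxo-manganese salen species delivers oxygen to one face of the cis aryl alkene, should set both stereocentres (C2 S, C3 R) under catalyst control, and the N-oxide additive should limit cis-to-trans leakage.

**Step 4**
Reactants: 4 2,6-dimethoxy-4-[(2S,3R)-3-methyloxiran-2-yl]phenyl pivalate; 5 5-methoxyresorcinol
Product: 6 4-[(1R,2R)-2-hydroxy-1-(3-hydroxy-5-methoxyphenoxy)propyl]-2,6-dimethoxyphenyl pivalate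
Conditions: Cs2CO3 (0.3 equiv), diphenol in fourfold excess, DMF, 70 °C
Reagents that add atoms: none
Why: Base-mediated SN2 opening of an aryl epoxide by a phenoxide (Williamson-type etherification) is expected at the benzylic carbon, which the aryl group activates while the pivaloyloxy substituent keeps it from ionising, and attack anti to the epoxide oxygen inverts that carbon (S to R) and leaves C2 (R) untouched, so the threo (1R,2R) ether should result as a pure addition product; the excess of the symmetric diphenol gives a single mono-ether and buffers the medium against pivaloyl transfer.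

**Step 5**
Reactants: 6 4-[(1R,2R)-2-hydroxy-1-(3-hydroxy-5-methoxyphenoxy)propyl]-2,6-dimethoxyphenyl pivalate
Product: 9 4-[(2R,3R)-7-hydroxy-5-methoxy-3-methyl-2,3-dihydro-1,4-benzodioxin-2-yl]-2,6-dimethoxyphenyl pivalate, via aryloxy-λ3-iodane 7 (not isolated), via 4aH-dienone 8 (not isolated)
Conditions: PhI(OAc)2 (1.1 equiv, added over 1 h), (CF3)2CHOH/CH2Cl2 (1:1), 0.01 M, −20 °C; then Zn dust, AcOH, 0 °C
Reagents that add atoms: none
Why: Proposed new method: ligand exchange of the C7 phenol at trivalent iodine gives aryloxy-λ3-iodane 7, and the C3 hydroxyl then adds to the para carbon C4a as iodobenzene and acetate leave (a phenoxenium-type process favoured by the fluoroalcohol), giving the 4aH-dienone 8, which tautomerises to phenol 9; the closest known reaction type is the hypervalent-iodine oxidative para-alkoxylation of phenols to quinol ethers and quinone monoketals, including spirocyclisation by tethered alcohols, which has not been applied to an ortho-fused C–H etherification of a para-unsubstituted phenol. The dioxane ring (O1, C2, C3, O4, C4a, C8a) closes as a six-membered ring onto a trigonal carbon, endo with respect to the C4a–C8a bond, and no spiro centre is formed. No stereocentre is created: O4 is the nucleophile, so C3 keeps its configuration and the threo arrangement of 6 becomes the trans (2R,3R) ring. The step needs closure at C4a and not at C8, both being ortho to C8a; this is expected from the larger LUMO coefficient at the para carbon, from the iodane on O7 that shields C6 and C8, and from the doubly vinylogous-ester stabilisation of the 2,5-dienone 8, although the flanking alkoxy groups do not stabilise charge at C4a by resonance. The pivalate removes the only other phenol and lowers the nucleophilicity of the second aryl ring, and high dilution should suppress intermolecular C–C coupling. Because 9 is a p-alkoxyphenol and more easily oxidised than 6, the oxidant is added slowly and the mixture is treated with Zn/AcOH before work-up, which should reduce any C4a acetoxy or hexafluoroisopropoxy quinone monoketal back to 9.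

**Step 6**
Reactants: 9 4-[(2R,3R)-7-hydroxy-5-methoxy-3-methyl-2,3-dihydro-1,4-benzodioxin-2-yl]-2,6-dimethoxyphenyl pivalate
Product: 10 4-[(2R,3R)-5-methoxy-3-methyl-7-(trifluoromethanesulfonyloxy)-2,3-dihydro-1,4-benzodioxin-2-yl]-2,6-dimethoxyphenyl pivalate
Conditions: PhNTf2, Et3N, DMAP (cat.), CH2Cl2, rt
Reagents that add atoms: N-phenylbis(trifluoromethanesulfonimide), O=S(=O)(N(c1ccccc1)S(=O)(=O)C(F)(F)F)C(F)(F)F
Why: O-sulfonylation of the only free hydroxyl (aryl triflate formation) converts the C7 oxygen into a leaving group for cross-coupling without touching the stereocentres.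

**Step 7**
Reactants: 10 the C7 triflate; 11 (E)-prop-1-enylboronic acid
Product: 12 2,6-dimethoxy-4-[(2R,3R)-5-methoxy-3-methyl-7-[(E)-prop-1-enyl]-2,3-dihydro-1,4-benzodioxin-2-yl]phenyl pivalate
Conditions: Pd(dppf)Cl2 (5 mol %), K3PO4, 1,4-dioxane/H2O, 80 °C
Reagents that add atoms: none
Why: Suzuki–Miyaura coupling (oxidative addition of zerovalent palladium into the aryl C–OTf bond, transmetalation and reductive elimination) proceeds with retention of the E geometry of the alkenylboron partner, and the hindered aryl pivalate is inert to the catalyst; any partial loss of the pivalate here would only anticipate step 8.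

**Step 8**
Reactants: 12 the pivalate of the target
Product: 13 2,6-dimethoxy-4-[(2R,3R)-5-methoxy-3-methyl-7-[(E)-prop-1-enyl]-2,3-dihydro-1,4-benzodioxin-2-yl]phenol (target)
Conditions: i-Bu2AlH (3 equiv), CH2Cl2, −78 → 0 °C; aq. potassium sodium tartrate
Reagents that add atoms: none
Why: Reductive cleavage of the aryl ester by hydride frees the phenol at low temperature under non-basic conditions, which avoids quinone-methide opening of the benzylic aryl ether and leaves the alkene and both stereocentres untouched.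

**Compound list**
1 | syringaldehyde | COc1cc(C=O)cc(OC)c1O | starting material
2 | 4-formyl-2,6-dimethoxyphenyl pivalate | COc1cc(C=O)cc(OC)c1OC(=O)C(C)(C)C | intermediate
3 | 2,6-dimethoxy-4-[(Z)-prop-1-enyl]phenyl pivalate | C/C=C\c1cc(OC)c(OC(=O)C(C)(C)C)c(OC)c1 | intermediate
4 | 2,6-dimethoxy-4-[(2S,3R)-3-methyloxiran-2-yl]phenyl pivalate | C[C@H]1O[C@H]1c1cc(OC)c(OC(=O)C(C)(C)C)c(OC)c1 | intermediate
5 | 5-methoxyresorcinol | COc1cc(O)cc(O)c1 | starting material
6 | 4-[(1R,2R)-2-hydroxy-1-(3-hydroxy-5-methoxyphenoxy)propyl]-2,6-dimethoxyphenyl pivalate | Oc1cc(OC)cc(c1)O[C@H](c1cc(OC)c(OC(=O)C(C)(C)C)c(OC)c1)[C@@H](C)O | intermediate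
7 | aryloxy-λ3-iodane: 4-[(1R,2R)-1-{3-[acetoxy(phenyl)-λ3-iodanyloxy]-5-methoxyphenoxy}-2-hydroxypropyl]-2,6-dimethoxyphenyl pivalate | CC(=O)OI(c1ccccc1)Oc1cc(OC)cc(c1)O[C@H](c1cc(OC)c(OC(=O)C(C)(C)C)c(OC)c1)[C@@H](C)O | intermediate (not isolated)
8 | 4aH-dienone: 4-[(2R,3R)-5-methoxy-3-methyl-7-oxo-2,3,4a,7-tetrahydro-1,4-benzodioxin-2-yl]-2,6-dimethoxyphenyl pivalate (C4a configuration not fixed; the centre is lost on tautomerisation) | O=C1C=C(OC)C2O[C@H](C)[C@@H](c3cc(OC)c(OC(=O)C(C)(C)C)c(OC)c3)OC2=C1 | intermediate (not isolated)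
9 | 4-[(2R,3R)-7-hydroxy-5-methoxy-3-methyl-2,3-dihydro-1,4-benzodioxin-2-yl]-2,6-dimethoxyphenyl pivalate | Oc1cc(OC)c2c(c1)O[C@H](c1cc(OC)c(OC(=O)C(C)(C)C)c(OC)c1)[C@@H](C)O2 | intermediate
10 | 4-[(2R,3R)-5-methoxy-3-methyl-7-(trifluoromethanesulfonyloxy)-2,3-dihydro-1,4-benzodioxin-2-yl]-2,6-dimethoxyphenyl pivalate | O=S(=O)(Oc1cc(OC)c2c(c1)O[C@H](c1cc(OC)c(OC(=O)C(C)(C)C)c(OC)c1)[C@@H](C)O2)C(F)(F)F | intermediate
11 | (E)-prop-1-enylboronic acid | C/C=C/B(O)O | starting material
12 | 2,6-dimethoxy-4-[(2R,3R)-5-methoxy-3-methyl-7-[(E)-prop-1-enyl]-2,3-dihydro-1,4-benzodioxin-2-yl]phenyl pivalate | C/C=C/c1cc(OC)c2c(c1)O[C@H](c1cc(OC)c(OC(=O)C(C)(C)C)c(OC)c1)[C@@H](C)O2 | intermediate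
13 | 2,6-dimethoxy-4-[(2R,3R)-5-methoxy-3-methyl-7-[(E)-prop-1-enyl]-2,3-dihydro-1,4-benzodioxin-2-yl]phenol | C/C=C/c1cc(OC)c2c(c1)O[C@H](c1cc(OC)c(O)c(OC)c1)[C@@H](C)O2 | target

Total step count: 8. Longest linear sequence: 8 steps, from syringaldehyde 1.

**Steps most likely to fail**

Step 5. The hydroxyl may close onto the ortho carbon C8 instead of C4a, the product phenol may be oxidised further faster than 6 is consumed, and intermolecular C–C coupling or acetoxylation of the electron-rich ring may outrun ring closure. The fallback uses known chemistry, sets out from epoxide 4 and comes back at 9. Epoxide 4 would be opened as in step 4 with 2-bromo-3-methoxyphenol (Cs2CO3 cat., DMF, 70 °C) to give 4-[(1R,2R)-1-(2-bromo-3-methoxyphenoxy)-2-hydroxypropyl]-2,6-dimethoxyphenyl pivalate F1. Intramolecular palladium-catalysed C–O coupling (Buchwald–Hartwig etherification: Pd(OAc)2, 2-(di-tert-butylphosphino)-1,1'-binaphthyl, Cs2CO3, toluene, 80 °C) would then close the dioxane ring at the bromine-bearing carbon with retention at C3, giving 2,6-dimethoxy-4-[(2R,3R)-5-methoxy-3-methyl-2,3-dihydro-1,4-benzodioxin-2-yl]phenyl pivalate F2. Sterically controlled C–H borylation ([Ir(OMe)(cod)]2, 4,4'-di-tert-butyl-2,2'-bipyridine, B2pin2, THF, 60 °C) should take place at C7, the only aromatic C–H without an ortho substituent, to give 2,6-dimethoxy-4-[(2R,3R)-5-methoxy-3-methyl-7-(4,4,5,5-tetramethyl-1,3,2-dioxaborolan-2-yl)-2,3-dihydro-1,4-benzodioxin-2-yl]phenyl pivalate F3. Oxidation (NaBO3·4H2O, THF/H2O, rt) would return phenol 9.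

Step 4. The phenoxide may attack the methyl-bearing carbon, the ambident resorcinolate may alkylate at carbon, partial ionisation at the benzylic carbon may erode the threo configuration, and the pivaloyl group may migrate to the phenoxide. The fallback removes the regiochemical choice by a double inversion at a single electrophilic carbon; it sets out from alkene 3 and comes back at 6. Alkene 3 would be isomerised (I2 cat., CH2Cl2, visible light) to 2,6-dimethoxy-4-[(E)-prop-1-enyl]phenyl pivalate F4. Shi epoxidation (D-fructose-derived ketone 1,2:4,5-di-O-isopropylidene-β-D-erythro-2,3-hexodiulo-2,6-pyranose, KHSO5 as 2KHSO5·KHSO4·K2SO4, K2CO3, Bu4NHSO4, MeCN/dimethoxymethane/aq. buffer, 0 °C) should give the trans-epoxide 2,6-dimethoxy-4-[(2R,3R)-3-methyloxiran-2-yl]phenyl pivalate F5. Opening with bromide at the benzylic carbon with inversion (LiBr, AcOH, THF, 0 °C) would give 4-[(1S,2R)-1-bromo-2-hydroxypropyl]-2,6-dimethoxyphenyl pivalate F6. Silylation (TBSOTf, 2,6-lutidine, CH2Cl2, −78 °C), which blocks re-closure to the epoxide, would give 4-[(1S,2R)-1-bromo-2-(tert-butyldimethylsilyloxy)propyl]-2,6-dimethoxyphenyl pivalate F7. Williamson displacement of the benzylic bromide by 5-methoxyresorcinol 5 in fourfold excess (Cs2CO3, DMF, rt), a second inversion, would give 4-[(1R,2R)-2-(tert-butyldimethylsilyloxy)-1-(3-hydroxy-5-methoxyphenoxy)propyl]-2,6-dimethoxyphenyl pivalate F8. Desilylation (HF·pyridine, THF, 0 °C) would return 6.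

Step 2. The Z-selectivity of the ethylidenation may be eroded, and the E-alkene would carry through as cis-benzodioxane material. The fallback fixes the geometry before the methyl group is attached; it sets out from aldehyde 2 and comes back at 3. Stork–Zhao olefination ((iodomethyl)triphenylphosphonium iodide, NaN(SiMe3)2, THF/DMPU, −78 °C) would give 4-[(Z)-2-iodoethenyl]-2,6-dimethoxyphenyl pivalate F9. Negishi coupling with retention of geometry (MeZnCl, Pd(PPh3)4, THF, rt) would return alkene 3.

**Further compounds**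
F1 | step 5 | 4-[(1R,2R)-1-(2-bromo-3-methoxyphenoxy)-2-hydroxypropyl]-2,6-dimethoxyphenyl pivalate | COc1cccc(O[C@H](c2cc(OC)c(OC(=O)C(C)(C)C)c(OC)c2)[C@@H](C)O)c1Br
F2 | step 5 | 2,6-dimethoxy-4-[(2R,3R)-5-methoxy-3-methyl-2,3-dihydro-1,4-benzodioxin-2-yl]phenyl pivalate | c1cc(OC)c2c(c1)O[C@H](c1cc(OC)c(OC(=O)C(C)(C)C)c(OC)c1)[C@@H](C)O2
F3 | step 5 | 2,6-dimethoxy-4-[(2R,3R)-5-methoxy-3-methyl-7-(4,4,5,5-tetramethyl-1,3,2-dioxaborolan-2-yl)-2,3-dihydro-1,4-benzodioxin-2-yl]phenyl pivalate | CC1(C)OB(OC1(C)C)c1cc(OC)c2c(c1)O[C@H](c1cc(OC)c(OC(=O)C(C)(C)C)c(OC)c1)[C@@H](C)O2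
F4 | step 4 | 2,6-dimethoxy-4-[(E)-prop-1-enyl]phenyl pivalate | C/C=C/c1cc(OC)c(OC(=O)C(C)(C)C)c(OC)c1
F5 | step 4 | 2,6-dimethoxy-4-[(2R,3R)-3-methyloxiran-2-yl]phenyl pivalate | C[C@H]1O[C@@H]1c1cc(OC)c(OC(=O)C(C)(C)C)c(OC)c1
F6 | step 4 | 4-[(1S,2R)-1-bromo-2-hydroxypropyl]-2,6-dimethoxyphenyl pivalate | Br[C@@H](c1cc(OC)c(OC(=O)C(C)(C)C)c(OC)c1)[C@@H](C)O
F7 | step 4 | 4-[(1S,2R)-1-bromo-2-(tert-butyldimethylsilyloxy)propyl]-2,6-dimethoxyphenyl pivalate | Br[C@@H](c1cc(OC)c(OC(=O)C(C)(C)C)c(OC)c1)[C@@H](C)O[Si](C)(C)C(C)(C)C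
F8 | step 4 | 4-[(1R,2R)-2-(tert-butyldimethylsilyloxy)-1-(3-hydroxy-5-methoxyphenoxy)propyl]-2,6-dimethoxyphenyl pivalate | Oc1cc(OC)cc(c1)O[C@H](c1cc(OC)c(OC(=O)C(C)(C)C)c(OC)c1)[C@@H](C)O[Si](C)(C)C(C)(C)C
F9 | step 2 | 4-[(Z)-2-iodoethenyl]-2,6-dimethoxyphenyl pivalate | I/C=C\c1cc(OC)c(OC(=O)C(C)(C)C)c(OC)c1
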